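The route is cut at the C2–C3 bond of the eight-membered ring C. One palladium-mediated 8-exo Heck closure of a C3 enol triflate onto the vinyl group at C22 of ring D forms that bond, closes ring C and installs the C1=C2–C3=C4 exocyclic diene. It exploits the C3=C4 edge shared by rings B and C, which holds the tether cis. The precursor is a tetrasubstituted triflate of the trans-fused A/B hydrindane (O9 silylated) that carries at C4 the C17–C19–C20 chain ending in ring D, a cyclopentane with vinyl trans to the chain. Its triflate regiochemistry is fixed by reductive triflation of a C4-substituted enone.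

Key step: step 24

Remark: labels C1–C26 and O9 follow the atom order of the target SMILES (rings A: C6,C8,C10,C11,C15; B: C3–C6,C15,C16; C: C2–C4,C17,C19–C22; D: C21–C25); the single enantiomers 1, 11 and 23 are assumed to be purchased.

**Part A – lactone carrying rings A and the seco-ring B (C3, C5, C6, C8, C10, C11, C15, C16)**

Step 1
Reactants: 1 (R)-4-(tert-butyldimethylsilyloxy)cyclopent-2-en-1-one
Product: 3 (S)-4-isopropylcyclopent-2-en-1-one, via trans-3-isopropyl-4-silyloxycyclopentanone 2 (not isolated)
Conditions: i-PrMgCl, CuBr·SMe2 (10 mol %), THF, −78 °C; then DBU, CH2Cl2, 0 °C → rt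
Reagents that add atoms: isopropylmagnesium chloride, CC(C)[Mg]Cl
Why: Copper-catalysed conjugate addition should place the isopropyl group anti to the silyloxy group and E1cB loss of silanolate then transposes the enone, so that C11 is set by the purchased carbinol centre.

Step 2
Reactants: 3 (S)-4-isopropylcyclopent-2-en-1-one
Product: 4 (S)-2-iodo-4-isopropylcyclopent-2-en-1-one
Conditions: I2, pyridine/CH2Cl2, 0 °C → rt
Reagents that add atoms: iodine, II
Why: α-Iodination of an enone by the pyridine addition/iodination/elimination sequence should functionalise only the α-carbon (future C6) and leave C11 untouched.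

Step 3
Reactants: 4 (S)-2-iodo-4-isopropylcyclopent-2-en-1-one
Product: 5 (S)-4-isopropyl-2-methylcyclopent-2-en-1-one
Conditions: Me4Sn, Pd2(dba)3 (2.5 mol %), AsPh3, CuI, NMP, 60 °C
Reagents that add atoms: tetramethylstannane, C[Sn](C)(C)C
Why: Stille coupling of an α-iodoenone under neutral conditions should install the C7 methyl without epimerising the γ-stereocentre.

Step 4
Reactants: 5 (S)-4-isopropyl-2-methylcyclopent-2-en-1-one
Product: 6 methyl [5-isopropyl-2-methyl-3-(trimethylsilyloxy)cyclopent-2-en-1-yl]acetate (acetate arm trans to isopropyl)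
Conditions: CH2=C(OMe)OSiMe3, Tf2NH (1 mol %), CH2Cl2, −78 °C; Et3N, non-aqueous work-up
Reagents that add atoms: 1-methoxy-1-(trimethylsilyloxy)ethene, C=C(OC)O[Si](C)(C)C
Why: Mukaiyama–Michael addition with silyl transfer should deliver the acetate unit (C16, C3) to C15 anti to the adjacent isopropyl group, which sets C15, and keep the C8/C6 enolate as its regiodefined silyl ether.

Step 5
Reactants: 6 methyl [5-isopropyl-2-methyl-3-(trimethylsilyloxy)cyclopent-2-en-1-yl]acetate
Product: 8 trans-fused 5-isopropyl-7a-methylhexahydrocyclopenta[c]pyran-3,7-dione (keto lactone), via hydroxymethyl keto ester 7 (not isolated)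
Conditions: 37 % aq. HCHO, Yb(OTf)3 (10 mol %), THF, rt; then p-TsOH (cat.), PhMe, 80 °C
Reagents that add atoms: formaldehyde, C=O
Why: Lewis-acid-catalysed Mukaiyama aldol hydroxymethylation should bring C5 onto the tetrasubstituted enol ether anti to the neighbouring C15 arm, which sets the quaternary C6 with the trans relationship of a trans-hydrindane, and acid then closes the δ-lactone.

Step 6
Reactants: 8 keto lactone
Product: 9 7-hydroxy lactone (hydroxyl cis to the 7a-methyl)
Conditions: NaBH4, MeOH/CH2Cl2, −40 °C; AcOH quench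
Reagents that add atoms: none
Why: Chemoselective borohydride reduction of the ketone beside the lactone should occur from the face opposite the angular methyl of the rigid trans-fused bicycle (as in 17-keto steroids), which sets C8 with O9 cis to C7, while the cold acidic quench suppresses acyl migration.

Step 7
Reactants: 9 7-hydroxy lactone
Product: 10 7-(tert-butyldimethylsilyloxy) lactone
Conditions: TBSOTf, 2,6-lutidine, CH2Cl2, −78 → 0 °C
Reagents that add atoms: tert-butyldimethylsilyl trifluoromethanesulfonate, CC(C)(C)[Si](C)(C)OS(=O)(=O)C(F)(F)F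
Why: Silyl triflate silylation is the standard way to protect a hindered secondary alcohol and does not enolise the lactone under lutidine.

**Part B – ring D and the C4–C17–C19–C20 chain**

Step 8
Reactants: 11 (S)-citronellal
Product: 12 (S)-3,7-dimethyl-2-methylideneoct-6-enal
Conditions: 37 % aq. HCHO, pyrrolidine (10 mol %), EtCO2H (10 mol %), i-PrOH, 45 °C
Reagents that add atoms: formaldehyde, C=O
Why: Amine-catalysed α-methylenation (Mannich condensation and elimination through the enamine) should add the future C22 to the α-carbon only, so the β-stereocentre (C25) is not touched.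

Step 9
Reactants: 12 (S)-3,7-dimethyl-2-methylideneoct-6-enal
Product: 13 (S)-5-methylcyclopent-1-ene-1-carbaldehyde
Conditions: Grubbs II (2 mol %), CH2Cl2 (0.02 M), 40 °C
Reagents that add atoms: none
Why: Ring-closing metathesis of the 1,6-diene with loss of isobutene should close ring D as the conjugated cyclopentene aldehyde.

Step 10
Reactants: 13 (S)-5-methylcyclopent-1-ene-1-carbaldehyde
Product: 14 [(S)-5-methylcyclopent-1-en-1-yl]methanol
Conditions: NaBH4, CeCl3·7H2O, MeOH, 0 °C
Reagents that add atoms: none
Why: Luche reduction should give clean 1,2-reduction of the enal to the allylic alcohol (C20).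

Step 11
Reactants: 14 [(S)-5-methylcyclopent-1-en-1-yl]methanol
Product: 15 tert-butyldimethyl{[(S)-5-methylcyclopent-1-en-1-yl]methoxy}silane
Conditions: TBSCl, imidazole, DMF, rt
Reagents that add atoms: tert-butyldimethylsilyl chloride, CC(C)(C)[Si](C)(C)Cl
Why: Standard silylation masks the primary alcohol so that the alkene can be hydroborated without borate formation.

Step 12
Reactants: 15 tert-butyldimethyl{[(S)-5-methylcyclopent-1-en-1-yl]methoxy}silane
Product: 17 pinacol boronate (boron on C22 trans to the CH2OTBS arm; arm cis to the C25 methyl), via catechol boronate 16 (not isolated)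
Conditions: catecholborane (2 equiv), neat, 100 °C; then pinacol, THF, rt
Reagents that add atoms: catecholborane, B1Oc2ccccc2O1; pinacol, CC(C)(O)C(C)(C)O
Why: Thermal syn hydroboration of the trisubstituted alkene should put boron on C22 and hydrogen on C21 from the face opposite the allylic C25 methyl (held pseudo-axial by allylic strain), which sets C21 and C22 in one event, and transesterification gives the stable pinacol ester.

Step 13
Reactants: 17 pinacol boronate
Product: 20 tert-butyl{[(1S,2R,5S)-2-ethenyl-5-methylcyclopentyl]methoxy}dimethylsilane, via vinyl boronate complex 18 (not isolated), via β-iodoalkyl boronate 19 (not isolated)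
Conditions: CH2=CHMgBr, THF/DMSO, 0 °C → rt; I2, MeOH, −78 °C; NaOMe, MeOH, −78 → 0 °C
Reagents that add atoms: vinylmagnesium bromide, C=C[Mg]Br
Why: Zweifel olefination (iodine-triggered 1,2-metallate shift, then anti elimination of the β-iodo boronate) should replace boron by vinyl with retention at C22.

Step 14
Reactants: 20 silyl ether of the vinylcyclopentane
Product: 21 [(1S,2R,5S)-2-ethenyl-5-methylcyclopentyl]methanol
Conditions: TBAF, THF, rt
Reagents that add atoms: none
Why: Fluoride cleaves the primary silyl ether without affecting the vinyl group.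

Step 15
Reactants: 21 [(1S,2R,5S)-2-ethenyl-5-methylcyclopentyl]methanol
Product: 22 [(1S,2R,5S)-2-ethenyl-5-methylcyclopentyl]methyl 4-methylbenzenesulfonate
Conditions: TsCl, Et3N, DMAP (cat.), CH2Cl2, 0 °C → rt
Reagents that add atoms: 4-methylbenzenesulfonyl chloride, Cc1ccc(cc1)S(Cl)(=O)=O
Why: Sulfonylation turns C20 into an electrophile that does not undergo halogen–metal exchange in the coupling that follows.

Step 16
Reactants: 23 (R)-3-bromo-2-methylpropan-1-ol
Product: 24 (R)-(3-bromo-2-methylpropoxy)(tert-butyl)dimethylsilane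
Conditions: TBSCl, imidazole, CH2Cl2, rt
Reagents that add atoms: tert-butyldimethylsilyl chloride, CC(C)(C)[Si](C)(C)Cl
Why: Silylation of the primary alcohol gives the protected C4–C17–C19 unit whose C17 centre comes from the chiral pool.

Step 17
Reactants: 24 (R)-(3-bromo-2-methylpropoxy)(tert-butyl)dimethylsilane; 22 tosylate of the vinylcyclopentylmethanol
Product: 26 silyl ether of (S)-2-methyl-4-[(1S,2R,5S)-2-ethenyl-5-methylcyclopentyl]butan-1-ol, via alkylmagnesium bromide 25 (not isolated)
Conditions: 24, Mg, THF, 40 °C; then 22, Li2CuCl4 (5 mol %), THF/NMP, −20 °C → rt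
Reagents that add atoms: none
Why: Copper-catalysed alkyl–alkyl cross-coupling of a primary Grignard reagent with a primary tosylate should form C19–C20 while the stereocentres, all β to the reacting carbons, stay untouched.

Step 18
Reactants: 26 silyl ether of the C4–C25 side chain
Product: 27 (S)-2-methyl-4-[(1S,2R,5S)-2-ethenyl-5-methylcyclopentyl]butan-1-ol
Conditions: TBAF, THF, rt
Reagents that add atoms: none
Why: Fluoride-mediated desilylation frees the C4 alcohol.

Step 19
Reactants: 27 side-chain alcohol
Product: 28 (1R,2S,3S)-1-ethenyl-2-[(S)-4-iodo-3-methylbutyl]-3-methylcyclopentane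
Conditions: I2, PPh3, imidazole, CH2Cl2, 0 °C
Reagents that add atoms: iodine, II
Why: Appel-type iodination converts the primary alcohol into the iodide needed for clean iodine–lithium exchange.

**Part C – union, ring B, key step**

Step 20
Reactants: 28 side-chain iodide; 10 silyloxy lactone
Product: 30 seco-ring-B hydroxy ketone (C3 ketone, C5 primary alcohol, O9-TBS; all eight stereocentres as in the target), via primary alkyllithium 29 (not isolated)
Conditions: 28, t-BuLi (2.1 equiv), Et2O/pentane, −78 °C; then 10, THF, −78 °C; aq. NH4Cl at −78 °C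
Reagents that add atoms: none
Why: Iodine–lithium exchange followed by mono-addition of the alkyllithium to the δ-lactone (the tetrahedral adduct persists at −78 °C) should form C3–C4 and unveil the C5 alcohol, and the cold quench avoids silyl migration.

Step 21
Reactants: 30 hydroxy ketone
Product: 31 keto aldehyde (C5 aldehyde, C3 ketone)
Conditions: Dess–Martin periodinane, NaHCO3, CH2Cl2, 0 °C → rt
Reagents that add atoms: none
Why: Buffered periodinane oxidation converts the neopentyl primary alcohol into the non-enolisable aldehyde under neutral conditions.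

Step 22
Reactants: 31 keto aldehyde
Product: 33 C4-substituted enone (C3 ketone, C4=C5; rings A/B trans-fused), via β-hydroxy ketone 32 (not isolated)
Conditions: KOH, MeOH, 0 °C → rt
Reagents that add atoms: none
Why: Intramolecular aldol condensation closes ring B because only the C4 enolate can reach the C5 aldehyde through a six-membered ring, and it creates no stereocentre.

Step 23
Reactants: 33 C4-substituted enone
Product: 35 C3 enol triflate (tetrasubstituted C3=C4; Heck precursor), via lithium C3 enolate 34 (not isolated)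
Conditions: Li (2.2 equiv), NH3/THF, t-BuOH (1 equiv), −78 °C; isoprene; NH3 removed; PhNTf2, THF, −78 °C → rt
Reagents that add atoms: N-phenylbis(trifluoromethanesulfonimide), O=S(=O)(N(c1ccccc1)S(=O)(=O)C(F)(F)F)C(F)(F)F
Why: Dissolving-metal conjugate reduction generates only the C3–C4 enolate, and O-triflation of that enolate fixes the tetrasubstituted triflate regiospecifically while the isolated vinyl group and the silyl ether survive.

Step 24
Reactants: 35 C3 enol triflate
Product: 36 O9-tert-butyldimethylsilyl ether of the target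
Conditions: Pd(PPh3)4 (20 mol %), K2CO3, 4 Å MS, MeCN (0.005 M), 85 °C
Reagents that add atoms: none
Why: Pd(0) adds oxidatively to the C3–OTf bond, the cationic vinylpalladium binds the C22 vinyl group and inserts it syn so that C3 bonds to the inner carbon C2 and palladium sits on C1, and syn β-hydride loss of the single C2–H releases the C1=C2 methylene conjugated with C3=C4. The closest known reaction type is the intramolecular Heck cyclisation of an enol triflate onto a monosubstituted alkene that closes an eight-membered carbocycle and leaves an exocyclic methylene. Ring C is closed in the 8-exo-trig mode. No stereocentre is formed, since all eight are already present and none lies on the path of the metal. The step needs exo instead of 9-endo insertion and no migration of the new alkene: the cis C3=C4 edge of ring B and the trans C21/C22 substituents of ring D hold the two termini close, the alkylpalladium on C1 has only the C2 hydrogen to lose, and carbonate removes the palladium hydride before it can re-add.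

Step 25
Reactants: 36 O9-silyl ether of the target
Product: 37 target (CNP0544018.1)
Conditions: TBAF, THF, 50 °C
Reagents that add atoms: none
Why: Fluoride cleaves the hindered secondary silyl ether under non-acidic conditions that leave the acid-sensitive exocyclic diene intact.

**Compound list**

1 | (R)-4-(tert-butyldimethylsilyloxy)cyclopent-2-en-1-one | O=C1C=C[C@H](O[Si](C)(C)C(C)(C)C)C1 | starting material
2 | trans-3-isopropyl-4-(tert-butyldimethylsilyloxy)cyclopentan-1-one | O=C1C[C@@H](C(C)C)[C@H](O[Si](C)(C)C(C)(C)C)C1 | intermediate (not isolated)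
3 | (S)-4-isopropylcyclopent-2-en-1-one | O=C1C=C[C@H](C(C)C)C1 | intermediate
4 | (S)-2-iodo-4-isopropylcyclopent-2-en-1-one | O=C1C(I)=C[C@H](C(C)C)C1 | intermediate
5 | (S)-4-isopropyl-2-methylcyclopent-2-en-1-one | O=C1C(C)=C[C@H](C(C)C)C1 | intermediate
6 | methyl [5-isopropyl-2-methyl-3-(trimethylsilyloxy)cyclopent-2-en-1-yl]acetate, acetate arm trans to isopropyl | COC(=O)C[C@@H]1C(C)=C(O[Si](C)(C)C)C[C@H]1C(C)C | intermediate
7 | methyl [2-(hydroxymethyl)-5-isopropyl-2-methyl-3-oxocyclopentyl]acetate, CH2OH and isopropyl both trans to the acetate arm | COC(=O)C[C@@H]1[C@@](C)(CO)C(=O)C[C@H]1C(C)C | intermediate (not isolated)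
8 | trans-fused 5-isopropyl-7a-methylhexahydrocyclopenta[c]pyran-3,7-dione (isopropyl cis to 4a-H) | O=C1C[C@H]2[C@H](C(C)C)CC(=O)[C@]2(C)CO1 | intermediate
9 | trans-fused 7-hydroxy-5-isopropyl-7a-methylhexahydrocyclopenta[c]pyran-3-one (OH cis to 7a-methyl) | O=C1C[C@H]2[C@H](C(C)C)C[C@@H](O)[C@]2(C)CO1 | intermediate
10 | 7-(tert-butyldimethylsilyloxy) derivative of 9 | O=C1C[C@H]2[C@H](C(C)C)C[C@@H](O[Si](C)(C)C(C)(C)C)[C@]2(C)CO1 | intermediate
11 | (S)-citronellal | O=CC[C@@H](C)CCC=C(C)C | starting material
12 | (S)-3,7-dimethyl-2-methylideneoct-6-enal | O=CC(=C)[C@@H](C)CCC=C(C)C | intermediate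
13 | (S)-5-methylcyclopent-1-ene-1-carbaldehyde | O=CC1=CCC[C@@H]1C | intermediate
14 | [(S)-5-methylcyclopent-1-en-1-yl]methanol | OCC1=CCC[C@@H]1C | intermediate
15 | tert-butyldimethyl{[(S)-5-methylcyclopent-1-en-1-yl]methoxy}silane | CC(C)(C)[Si](C)(C)OCC1=CCC[C@@H]1C | intermediate
16 | catechol boronate: 2-[2-(TBSO-methyl)-3-methylcyclopentyl]-1,3,2-benzodioxaborole, B trans to the arm, arm cis to methyl | CC(C)(C)[Si](C)(C)OC[C@@H]1[C@@H](B2Oc3ccccc3O2)CC[C@@H]1C | intermediate (not isolated)
17 | pinacol boronate, same configuration as 16 | CC(C)(C)[Si](C)(C)OC[C@@H]1[C@@H](B2OC(C)(C)C(C)(C)O2)CC[C@@H]1C | intermediate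
18 | bromomagnesium vinyl boronate complex of 17 | CC(C)(C)[Si](C)(C)OC[C@@H]1[C@@H]([B-]2(C=C)OC(C)(C)C(C)(C)O2)CC[C@@H]1C.[Mg+]Br | intermediate (not isolated)
19 | β-iodoalkyl pinacol boronate (mixture at the boron-bearing carbon) | CC(C)(C)[Si](C)(C)OC[C@@H]1[C@@H](C(CI)B2OC(C)(C)C(C)(C)O2)CC[C@@H]1C | intermediate (not isolated)
20 | tert-butyl{[(1S,2R,5S)-2-ethenyl-5-methylcyclopentyl]methoxy}dimethylsilane | CC(C)(C)[Si](C)(C)OC[C@@H]1[C@@H](C=C)CC[C@@H]1C | intermediate
21 | [(1S,2R,5S)-2-ethenyl-5-methylcyclopentyl]methanol | OC[C@@H]1[C@@H](C=C)CC[C@@H]1C | intermediate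
22 | [(1S,2R,5S)-2-ethenyl-5-methylcyclopentyl]methyl 4-methylbenzenesulfonate | Cc1ccc(cc1)S(=O)(=O)OC[C@@H]1[C@@H](C=C)CC[C@@H]1C | intermediate
23 | (R)-3-bromo-2-methylpropan-1-ol | OC[C@@H](C)CBr | starting material
24 | (R)-(3-bromo-2-methylpropoxy)(tert-butyl)dimethylsilane | CC(C)(C)[Si](C)(C)OC[C@@H](C)CBr | intermediate
25 | [3-(tert-butyldimethylsilyloxy)-2-methylpropyl]magnesium bromide, configuration as in 24 | CC(C)(C)[Si](C)(C)OC[C@@H](C)C[Mg]Br | intermediate (not isolated)
26 | tert-butyldimethylsilyl ether of 27 | CC(C)(C)[Si](C)(C)OC[C@@H](C)CC[C@@H]1[C@@H](C=C)CC[C@@H]1C | intermediate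
27 | (S)-2-methyl-4-[(1S,2R,5S)-2-ethenyl-5-methylcyclopentyl]butan-1-ol | OC[C@@H](C)CC[C@@H]1[C@@H](C=C)CC[C@@H]1C | intermediate
28 | (1R,2S,3S)-1-ethenyl-2-[(S)-4-iodo-3-methylbutyl]-3-methylcyclopentane | IC[C@@H](C)CC[C@@H]1[C@@H](C=C)CC[C@@H]1C | intermediate
29 | primary alkyllithium from 28 | [Li]C[C@@H](C)CC[C@@H]1[C@@H](C=C)CC[C@@H]1C | intermediate (not isolated)
30 | seco-ring-B hydroxy ketone (C3 ketone, C5 CH2OH, O9-TBS), stereocentres as in the target | O=C(C[C@H]1[C@H](C(C)C)C[C@@H](O[Si](C)(C)C(C)(C)C)[C@]1(C)CO)C[C@@H](C)CC[C@@H]1[C@@H](C=C)CC[C@@H]1C | intermediate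
31 | seco-ring-B keto aldehyde (C3 ketone, C5 CHO) | O=C(C[C@H]1[C@H](C(C)C)C[C@@H](O[Si](C)(C)C(C)(C)C)[C@]1(C)C=O)C[C@@H](C)CC[C@@H]1[C@@H](C=C)CC[C@@H]1C | intermediate
32 | β-hydroxy ketone from aldol closure of ring B (mixture at C4 and C5) | O=C1C[C@H]2[C@H](C(C)C)C[C@@H](O[Si](C)(C)C(C)(C)C)[C@]2(C)C(O)C1[C@@H](C)CC[C@@H]1[C@@H](C=C)CC[C@@H]1C | intermediate (not isolated)
33 | C4-substituted hydrindenone (C3 ketone, C4=C5) with the C17 side chain and ring D | O=C1C[C@H]2[C@H](C(C)C)C[C@@H](O[Si](C)(C)C(C)(C)C)[C@]2(C)C=C1[C@@H](C)CC[C@@H]1[C@@H](C=C)CC[C@@H]1C | intermediate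
34 | lithium C3 enolate (C3=C4) of the saturated ketone | [Li]OC1=C(C[C@@]2(C)[C@H](O[Si](C)(C)C(C)(C)C)C[C@@H](C(C)C)[C@@H]2C1)[C@@H](C)CC[C@@H]1[C@@H](C=C)CC[C@@H]1C | intermediate (not isolated)
35 | C3 enol triflate tethered to the vinylcyclopentane (Heck precursor) | FC(F)(F)S(=O)(=O)OC1=C(C[C@@]2(C)[C@H](O[Si](C)(C)C(C)(C)C)C[C@@H](C(C)C)[C@@H]2C1)[C@@H](C)CC[C@@H]1[C@@H](C=C)CC[C@@H]1C | intermediate
36 | O9-tert-butyldimethylsilyl ether of the target | C=C1C2=C(C[C@@]3(C)[C@H](O[Si](C)(C)C(C)(C)C)C[C@@H](C(C)C)[C@@H]3C2)[C@@H](C)CC[C@@H]2[C@@H]1CC[C@@H]2C | intermediate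
37 | CNP0544018.1 | C=C1C2=C(C[C@@]3(C)[C@H](O)C[C@@H](C(C)C)[C@@H]3C2)[C@@H](C)CC[C@@H]2[C@@H]1CC[C@@H]2C | target

**Step count and risk**

Total steps: 25. Longest linear sequence: 17 steps (11 to 37 through steps 8–15 and 17–25).

Step 24 (Heck closure). The eight-membered ring may close more slowly than the vinylpalladium is reduced, insertion may drift to the 9-endo mode, or the palladium hydride may re-add and move the exocyclic alkene. The fallback sets out from 35 and comes back at 36. Osmium-catalysed dihydroxylation (OsO4, NMO) of the monosubstituted vinyl group only should give the diol F1, and periodate cleavage the C2 aldehyde F2. An intramolecular Nozaki–Hiyama–Kishi coupling (CrCl2, cat. NiCl2, DMSO, high dilution) between the C3 triflate and the aldehyde then closes ring C as the allylic alcohol F3. Dess–Martin oxidation gives the cross-conjugated C2 ketone F4, and methylenation with the Petasis reagent (Cp2TiMe2, PhMe, 70 °C) gives 36.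

Step 12 (hydroboration). Borane may approach both faces of the cyclopentene, since only one allylic methyl discriminates them, and thermal addition of catecholborane to a trisubstituted alkene may stall. The fallback sets out from 15 and comes back at 17, and replaces substrate control by reagent control. Hydroboration with monoisopinocampheylborane, using the antipode whose own facial preference reinforces attack anti to the methyl (drawn for the reagent from (+)-α-pinene), should give the alkyl(isopinocampheyl)borane F5. Acetaldehyde expels α-pinene and leaves the diethyl boronate F6, and exchange with pinacol gives 17.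

Step 17 (alkyl–alkyl coupling). Substitution at the β-branched C20 tosylate by a β-branched Grignard reagent may be slower than homocoupling and reduction of the organometallic. The fallback sets out from 22 and 24 and comes back at 26, and uses a stabilised carbanion instead of copper catalysis. Sodium iodide in acetone converts 22 into the iodide F7, and sodium benzenesulfinate in DMF converts 24 into the sulfone F8. Lithiated F8 (n-BuLi, THF/DMPU, −78 °C → rt) is alkylated by F7 to the sulfone F9, and reductive desulfonylation (Mg, MeOH) gives 26.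

Further compounds
F1 | step 24 | diol from dihydroxylation of the C22 vinyl group of 35 (mixture at the new carbinol) | FC(F)(F)S(=O)(=O)OC1=C(C[C@@]2(C)[C@H](O[Si](C)(C)C(C)(C)C)C[C@@H](C(C)C)[C@@H]2C1)[C@@H](C)CC[C@@H]1[C@@H](C(O)CO)CC[C@@H]1C
F2 | step 24 | C3 enol triflate with a formyl group (C2) on C22 | FC(F)(F)S(=O)(=O)OC1=C(C[C@@]2(C)[C@H](O[Si](C)(C)C(C)(C)C)C[C@@H](C(C)C)[C@@H]2C1)[C@@H](C)CC[C@@H]1[C@@H](C=O)CC[C@@H]1C
F3 | step 24 | tetracyclic C2 allylic alcohol (mixture at C2), O9-TBS | OC1C2=C(C[C@@]3(C)[C@H](O[Si](C)(C)C(C)(C)C)C[C@@H](C(C)C)[C@@H]3C2)[C@@H](C)CC[C@@H]2[C@@H]1CC[C@@H]2C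
F4 | step 24 | tetracyclic C2 ketone conjugated with C3=C4, O9-TBS | O=C1C2=C(C[C@@]3(C)[C@H](O[Si](C)(C)C(C)(C)C)C[C@@H](C(C)C)[C@@H]3C2)[C@@H](C)CC[C@@H]2[C@@H]1CC[C@@H]2C
F5 | step 12 | alkyl(isopinocampheyl)borane from 15 (boron on C22 trans to the CH2OTBS arm) | CC(C)(C)[Si](C)(C)OC[C@@H]1[C@@H](B[C@@H]2C[C@@H]3C[C@H]([C@H]2C)C3(C)C)CC[C@@H]1C
F6 | step 12 | diethyl boronate corresponding to 17 | CC(C)(C)[Si](C)(C)OC[C@@H]1[C@@H](B(OCC)OCC)CC[C@@H]1C
F7 | step 17 | (1R,2S,3S)-1-ethenyl-2-(iodomethyl)-3-methylcyclopentane | IC[C@@H]1[C@@H](C=C)CC[C@@H]1C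
F8 | step 17 | tert-butyldimethylsilyl ether of 2-methyl-3-(phenylsulfonyl)propan-1-ol, configuration as in 24 | CC(C)(C)[Si](C)(C)OC[C@@H](C)CS(=O)(=O)c1ccccc1
F9 | step 17 | C19 phenyl sulfone of 26 (mixture at C19) | CC(C)(C)[Si](C)(C)OC[C@@H](C)C(S(=O)(=O)c1ccccc1)C[C@@H]1[C@@H](C=C)CC[C@@H]1C
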